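The readings are calculated with made-up constants; scatter was added.

| flask | D | J | Z | remark | time |
|---|---|---|---|---|---|
| south | 0.50 M | 190 mM (held) | 11 mM | run made earlier |  |
| east | 0.50 M | 190 mM (held) | 24 mM | run made earlier |  |
| north | 0.50 M | 190 mM (held) | 52 mM | run made earlier |  |
| gamma | 0.50 M | 190 mM (held) | 10.0 mM |  | 5.0 d |
| zeta | 0.50 M | 190 mM (held) | 25.0 mM |  | 5.0 d |
| alpha | 0.50 M | 190 mM (held) | 62.0 mM |  | 5.0 d |

| run | time / d | X / % | D / % | E / % |
|---|---|---|---|---|
| south | 0.208 | 1.8 | 63.8 | 20.1 |
| south | 0.625 | 9.4 | 27.4 | 42.4 |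
| south | 1.25 | 14.4 | 8.4 | 55.6 |
| south | 1.67 | 18.1 | 4.4 | 58.6 |
| south | 2.50 | 18.9 | 2.8 | 63.2 |
| east | 0.208 | 2.9 | 62.4 | 19.4 |
| east | 0.625 | 9.3 | 27.1 | 43.0 |
| east | 1.25 | 17.3 | 8.9 | 53.4 |
| east | 1.67 | 16.0 | 5.7 | 58.4 |
| east | 2.50 | 20.8 | 1.6 | 61.3 |
| north | 0.208 | 0 | 58.9 | 18.3 |
| north | 0.625 | 10.4 | 26.2 | 41.0 |
| north | 1.25 | 13.3 | 8.3 | 50.6 |
| north | 1.67 | 15.7 | 4.8 | 54.8 |
| north | 2.50 | 19.2 | 2.2 | 57.5 |

(standard deviation of a reading: 1 percentage point)

- at the start none of J is in solution
- a reading of D is of its free form alone

* which of these there is most of at the end, counted by the D in it, gamma (D / E / X)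
* which of these there is most of at the end, counted by the D in it, zeta (D / E / X)
* which of these there is most of at the end, counted by the D in it, alpha (D / E / X)
* the largest of these amounts at the end, in percent of the D charged, gamma
* the largest of these amounts at the end, in percent of the D charged, zeta
* the largest of these amounts at the end, in percent of the D charged, alpha

- The easy step is to count charges: I set cZ against cD and ask what part of D stays for the other products if each Z takes one D away. For alpha, one minus cZ over cD is 87.6%, and I call this the free share. For gamma it is 98.0%, and for the north run 89.6%.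
- The readings allow this count: at 2.50 d E in the north run over E in the south run reads 0.910, while the free shares of those runs give 0.916.
- Now I turn the question round. X and E together fit inside the free share, so for X to end above E in alpha, E would have to stay below half of it, which is 43.8%.
- But the north run already shows E at 57.5% at 2.50 d, and E rose at each of its readings. Scaled by the free shares, that reading gives an estimate of 56.2% for alpha at that time, so my estimate stands 12 percentage points above the mark.
- So I expect E on top in alpha, and also in gamma and zeta, which carry less Z. The number I commit to is a ratio: E in alpha over E in gamma should be 0.894.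
- The forecast names E, E and E, with 66% for gamma, 64% for zeta and 60% for alpha. It writes “Whether this loss is stoichiometric or saturating is uncertain”, and its alpha over gamma ratio of 0.909 stands a little above my 0.894.

- The flask gives E, E and E, with 68.8% in gamma, 66.6% in zeta and 61.3% in alpha.

    J ⇌ Q, rate k1*(csat - [Q]) (kL = 0.0861 h⁻¹)
    D + Q → X (k = 0.190 L mol⁻¹ h⁻¹)
    D → E (k = 0.0511 h⁻¹)
    D + Z → G (k = 7.98 L mol⁻¹ h⁻¹)
    D ⇌ L (K = 1.14, k = 0.0270 h⁻¹)

- In alpha at 5.00 d, G stands at 12.4% with 0% of the Z charge left, so Z is the limiting reagent of that side step. E in alpha over E in gamma comes to 0.891, against the 0.894 from the free shares. Applied to gamma's 71.9% at 50.0 d, my free-share ratio of 0.894 gives 64.3%, and alpha left as long stands at 64.1%.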